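If a flask stalls with substrate still in it, ask how long it really worked.

all flasks: free catalyst 0.0400 M

| run | substrate | partner | time |
|---|---|---|---|
| west | 0.800 M | 1.20 M |  |
| east | 0.480 M | 0.880 M |  |
| north-east | 1.20 M | 1.20 M |  |
| north-west | 0.800 M | 1.80 M |  |
| north | 0.200 M | 0.300 M | 100 h |

| run | time / h | [target] / M |
|---|---|---|
| west run | 4.0 | 0.082 |
| west run | 6.3 | 0.126 |
| west run | 10 | 0.154 |
| west run | 16 | 0.202 |
| west run | 25 | 0.241 |
| west run | 40 | 0.271 |
| west run | 63 | 0.293 |
| west run | 100 | 0.315 |
| east run | 4.0 | 0.107 |
| east run | 6.3 | 0.160 |
| east run | 10 | 0.206 |
| east run | 16 | 0.265 |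
| east run | 25 | 0.288 |
| east run | 40 | 0.315 |
| east run | 63 | 0.322 |
| east run | 100 | 0.328 |
| north-east run | 4.0 | 0.064 |
| north-east run | 6.3 | 0.076 |
| north-east run | 10 | 0.115 |
| north-east run | 16 | 0.138 |
| north-east run | 25 | 0.161 |
| north-east run | 40 | 0.200 |
| north-east run | 63 | 0.221 |
| north-east run | 100 | 0.227 |
| north-west run | 4.0 | 0.109 |
| north-west run | 6.3 | 0.161 |
| north-west run | 10 | 0.201 |
| north-west run | 16 | 0.252 |
| north-west run | 25 | 0.294 |
| north-west run | 40 | 0.337 |
| north-west run | 63 | 0.356 |
| north-west run | 100 | 0.368 |

(scatter of a reading: 0.004 M)

1. reaction order in [partner] at the outset, round the charge of the west run, defined at two percent of the substrate turned into target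
2. reaction order in [substrate] at the outset, round the charge of the west run, defined at two percent of the substrate turned into target (one fixed amount of target, the same in the runs compared)
3. target in the north run at 100 h, as a share of the substrate charged

- Overall: substrate + partner -> target, with free catalyst as catalyst.
- Constant volume, constant temperature.
- Readings of a species count what is bound in complexes too.
- An order is taken over about fifteen percent of the charge, up and down.

1. Read the early rate as the target at 4.0 h over that time: in the west run, 0.02050 M h⁻¹. Against west, the north-west run gives a partner order of 0.702 and the north-east run a substrate order of −0.611.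

2. Treat both as too small in size, since a mean rate trails the outset rate, and more so in the faster flask. My reckoning takes about 1 in c(partner) and minus 1 in c(substrate). Check it on the east run: the rule gives a rate ratio to west of 1.22, and the readings give 1.30.

3. Define the working time, the last target reading divided by the early rate. It is the time the flask would need at its early rate to make what it finally made. West gives 15.4 h, east 12.3 h, north-east 14.2 h and north-west 13.5 h. Their mean is 13.8 h.

4. Solve two extremes for the north run, whose c(partner)/c(substrate) equals west's, so by that rule its early rate should stand near west's. If it made west's share, it would reach 39.4 %. West's amount, 0.315 M, is more than the north charge of 0.200 M, so the other extreme is 100 %.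

5. Put the answer back in. At west's early rate, turning the whole north charge needs 9.76 h of working time, less than the mean. At its own early rate, the east charge needs 17.9 h, more than the mean, and the east run read 68.3 % of its substrate at 100 h. So I place the north run between that share and 100 %.

6. The forecast gave 0.7, −0.8 and 85 %, in its words: “Conversion should be high but incomplete”. Its orders differ from mine; its share lies inside my bracket.

7. At 100 h the north run has turned 72.2 % of its substrate into target.

    free catalyst + substrate ⇌ catalyst-substrate complex, settled at all times (24.80 L mol⁻¹)
    free catalyst + partner ⇌ catalyst-reagent complex, settled at all times (0.6140 L mol⁻¹)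
    catalyst-substrate complex + catalyst-reagent complex → target + 2 free catalyst (590.4 L mol⁻¹ h⁻¹)
    2 free catalyst → 2 spent catalyst (14.72 L mol⁻¹ h⁻¹)
    2 partner → lost reagent (0.1001 L mol⁻¹ h⁻¹)

8. That is 0.144 M, near the lower edge of the bracket. The outset orders come to 0.94 in c(partner) and −0.99 in c(substrate). At west's early rate, the north run's working time is 7.05 h, about half of the mean from the earlier runs. In the east run, target comes to half of the substrate charged at 13.4 h, and at east's early rate that amount takes 8.97 h of working time.

The readings stem from a simulated flask for an exercise, noise included.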